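The route rests on cutting the bond between the quaternary cyclopentane carbon C1 and the carbinol carbon C1' of the cyclohexane, the most crowded bond of the molecule. It is made while both carbons are still trigonal. A cyclopentenyl Grignard reagent (C1 sp2, C3–Br already in place) adds to the C1' carbonyl of an epoxy ketone cut out of limonene oxide. The step exploits the C1' hydroxyl as a latent ketone and the C4'–C5' epoxide as the element that steers the attack. The epoxide later becomes the trans Br/Cl pair through one bromonium ion. The small group comes last: the C1 methyl enters by radical hydromethylation.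

Key step: step 6

Remark: atom labels are cyclopentane C1 (quaternary), C2 (CMe2), C3 (CHBr), C4, C5, and cyclohexane C1' (carbinol), C2', C3', C4' (CClMe), C5' (CHBr), C6'. Compound 1 and isomerically pure 7 are taken as commercial.

Step 1
Reactants: 1 2,2-dimethylcyclopentane-1,3-dione
Product: 2 (R)-3-hydroxy-2,2-dimethylcyclopentan-1-one
Conditions: (S)-Me-CBS oxazaborolidine (10 mol %), BH3·SMe2 (0.6 equiv), THF, −20 °C; MeOH quench
Reagents that add atoms: none
Why: Corey–Bakshi–Shibata reduction used as a desymmetrisation, in which the catalyst distinguishes the two enantiotopic faces of either carbonyl, treats quaternary C2 as the large and CH2 as the small substituent, and should therefore give the (R)-carbinol, while the hindered hydroxy ketone is reduced further only slowly.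

Step 2
Reactants: 2 (R)-3-hydroxy-2,2-dimethylcyclopentan-1-one
Product: 4 (S)-3-bromo-2,2-dimethylcyclopentan-1-one, via triflate 3 (not isolated)
Conditions: Tf2O, pyridine, CH2Cl2, −20 °C; then n-Bu4NBr (1.1 equiv), toluene, 0 °C → rt
Reagents that add atoms: tetrabutylammonium bromide CCCC[N+](CCCC)(CCCC)CCCC.[Br-]
Why: Sulfonate formation and SN2 displacement invert C3 to (S), because the acyl-bearing C2 disfavours ionisation and methyl shift and the cyclopentyl triflate reacts far faster than the neopentyl bromide product can exchange with bromide.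

Step 3
Reactants: 4 (S)-3-bromo-2,2-dimethylcyclopentan-1-one
Product: 5 (S)-3-bromo-2,2-dimethylcyclopentan-1-one hydrazone
Conditions: N2H4·H2O, Et3N, EtOH, 60 °C
Reagents that add atoms: hydrazine NN
Why: Hydrazone condensation at the only carbonyl, with the neopentyl secondary bromide too hindered for substitution by hydrazine and C3 not epimerisable because C2 is quaternary.

Step 4
Reactants: 5 (S)-3-bromo-2,2-dimethylcyclopentan-1-one hydrazone
Product: 6 (S)-4-bromo-1-iodo-5,5-dimethylcyclopent-1-ene
Conditions: I2 (2.2 equiv), 1,1,3,3-tetramethylguanidine, Et2O, 0 °C → rt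
Reagents that add atoms: iodine II
Why: Barton vinyl iodide synthesis, in which iodine oxidises the hydrazone, N2 is lost and elimination can only go toward the single α-CH2 (C5), which fixes the C1(I)=C5 olefin.

Step 5
Reactants: 7 (+)-trans-limonene oxide, (1S,2R,4R)-1-methyl-4-(prop-1-en-2-yl)-7-oxabicyclo[4.1.0]heptane
Product: 10 (1R,6S)-6-methyl-7-oxabicyclo[4.1.0]heptan-3-one, via methoxy hydroperoxide 8 (not isolated), via TEMPO ether 9 (not isolated)
Conditions: O3, MeOH, −78 °C; FeSO4·7H2O, TEMPO, −78 °C → rt; then mCPBA, CH2Cl2, 0 °C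
Reagents that add atoms: TEMPO CC1(C)CCCC(C)(C)N1[O]
Why: Oxodealkenylation (Criegee ozonolysis in methanol, Fe(II) reduction of the hydroperoxide, β-scission, aminoxyl trapping, peracid oxidation of the alkoxyamine) turns the isopropenyl-bearing carbon into the C1' ketone, erases that stereocentre and leaves the two epoxide stereocentres (future C4', C5') untouched.

Step 6
Reactants: 6 (S)-4-bromo-1-iodo-5,5-dimethylcyclopent-1-ene; 10 (1R,6S)-6-methyl-7-oxabicyclo[4.1.0]heptan-3-one
Product: 13 (1R,3R,6S)-3-[(4S)-4-bromo-5,5-dimethylcyclopent-1-en-1-yl]-6-methyl-3-(triethylsilyloxy)-7-oxabicyclo[4.1.0]heptane, via vinylmagnesium chloride 11 (not isolated), via magnesium alkoxide 12 (not isolated)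
Conditions: 6, i-PrMgCl·LiCl, THF, −20 → 0 °C; LaCl3·2LiCl, then 10, −78 °C; then Et3SiOTf, −78 → −20 °C
Reagents that add atoms: triethylsilyl trifluoromethanesulfonate CC[Si](CC)(CC)OS(=O)(=O)C(F)(F)F
Why: Iodine–magnesium exchange at the C(sp2)–I bond of 6 gives the vinyl Grignard 11, which under LaCl3·2LiCl activation adds 1,2 to the C1' carbonyl of 10, and the alkoxide 12 is silylated in the same flask. The closest known reaction type is the lanthanide-promoted addition of Grignard reagents to hindered, enolisable ketones. No ring is closed. The one new stereocentre, C1', is controlled by the C4'–C5' epoxide: in the half-chair of 10 the bulky nucleophile takes the equatorial path on the face opposite to the epoxide oxygen, which shields the other face sterically and by lone-pair repulsion, so that the C1'–O bond ends cis to the epoxide. The step needs exchange at iodine without touching the neopentyl secondary C3–Br bond (secured by the much faster exchange of sp2 iodides and the mild magnesium reagent), and it needs addition instead of enolisation with β-opening of the epoxide (secured by the low basicity and high oxophilicity of the lanthanum-modified reagent at low temperature). Because C1 is still trigonal, the bond that will later link two fully substituted carbons forms without neopentyl-type strain.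

Step 7
Reactants: 13 (1R,3R,6S)-3-[(4S)-4-bromo-5,5-dimethylcyclopent-1-en-1-yl]-6-methyl-3-(triethylsilyloxy)-7-oxabicyclo[4.1.0]heptane
Product: 15 {[(1R,3S,4S)-3-bromo-1-[(4S)-4-bromo-5,5-dimethylcyclopent-1-en-1-yl]-4-chloro-4-methylcyclohexyl]oxy}triethylsilane, via bromohydrin 14 (not isolated)
Conditions: HBr (1.0 equiv, Et2O), CH2Cl2, −78 °C; then 1-chloro-N,N,2-trimethylprop-1-en-1-amine, −40 °C → rt
Reagents that add atoms: hydrogen bromide Br; 1-chloro-N,N,2-trimethylprop-1-en-1-amine CC(C)=C(Cl)N(C)C
Why: Acidic trans-diaxial (Fürst–Plattner, Markovnikov) epoxide opening puts bromide on tertiary C4'; neutral activation of the secondary C5' hydroxyl then lets the antiperiplanar bromine expel it (neighbouring-group participation), and chloride opens the resulting bromonium ion anti at the tertiary carbon, giving net retention at C4' and inversion at C5', while any diaxial tertiary-bromide regioisomer can return to the same ion and drain to the diequatorial tertiary chloride, and the silyl ether blocks transannular ether formation.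

Step 8
Reactants: 15 {[(1R,3S,4S)-3-bromo-1-[(4S)-4-bromo-5,5-dimethylcyclopent-1-en-1-yl]-4-chloro-4-methylcyclohexyl]oxy}triethylsilane
Product: 16 (1R,3S,4S)-3-bromo-1-[(4S)-4-bromo-5,5-dimethylcyclopent-1-en-1-yl]-4-chloro-4-methylcyclohexan-1-ol
Conditions: HF·pyridine, pyridine, THF, 0 °C
Reagents that add atoms: none
Why: Buffered fluoride cleavage of the silyl ether, which involves no strong base or strong acid, so the tertiary chloride, the two secondary bromides and the tertiary allylic alcohol should survive.

Step 9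
Reactants: 16 (1R,3S,4S)-3-bromo-1-[(4S)-4-bromo-5,5-dimethylcyclopent-1-en-1-yl]-4-chloro-4-methylcyclohexan-1-ol
Product: 18 (1R,3S,4S)-3-bromo-1-[(1R,3S)-3-bromo-1,2,2-trimethylcyclopentyl]-4-chloro-4-methylcyclohexan-1-ol, via sulfonylhydrazide adduct 17 (not isolated)
Conditions: n-C8H17SO2NHNH2, aq CH2O, THF, rt; then 16, Fe(acac)3 (cat.), PhSiH3, MeOH, rt; then MeOH, 60 °C
Reagents that add atoms: formaldehyde C=O
Why: Metal-hydride hydrogen-atom-transfer hydromethylation, in which Fe–H gives H• to C5, the tertiary C1 radical adds to the small formaldehyde sulfonylhydrazone and loss of sulfinate and N2 leaves CH3; the one-carbon unit should enter trans to C3–Br, so that the bulky cyclohexyl group and the bromine both become pseudo-equatorial (1,3-cis) and C1 is set as (R).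

Compound list
1 | 2,2-dimethylcyclopentane-1,3-dione | CC1(C)C(=O)CCC1=O | starting material
2 | (R)-3-hydroxy-2,2-dimethylcyclopentan-1-one | CC1(C)[C@H](O)CCC1=O | intermediate
3 | (R)-2,2-dimethyl-3-oxocyclopentyl trifluoromethanesulfonate | CC1(C)[C@H](OS(=O)(=O)C(F)(F)F)CCC1=O | intermediate
4 | (S)-3-bromo-2,2-dimethylcyclopentan-1-one | CC1(C)[C@@H](Br)CCC1=O | intermediate
5 | (S)-3-bromo-2,2-dimethylcyclopentan-1-one hydrazone | CC1(C)[C@@H](Br)CCC1=NN | intermediate
6 | (S)-4-bromo-1-iodo-5,5-dimethylcyclopent-1-ene | CC1(C)[C@@H](Br)CC=C1I | intermediate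
7 | (+)-trans-limonene oxide, (1S,2R,4R)-1-methyl-4-(prop-1-en-2-yl)-7-oxabicyclo[4.1.0]heptane | C[C@]12CC[C@@H](C(C)=C)C[C@H]1O2 | starting material
8 | (1S,2R,4R)-4-(2-hydroperoxy-2-methoxypropan-2-yl)-1-methyl-7-oxabicyclo[4.1.0]heptane (acetal carbon unassigned) | C[C@]12CC[C@@H](C(C)(OC)OO)C[C@H]1O2 | intermediate
9 | 1-{[(1R,6S)-6-methyl-7-oxabicyclo[4.1.0]heptan-3-yl]oxy}-2,2,6,6-tetramethylpiperidine (C3 epimers) | C[C@]12CCC(ON3C(C)(C)CCCC3(C)C)C[C@H]1O2 | intermediate
10 | (1R,6S)-6-methyl-7-oxabicyclo[4.1.0]heptan-3-one | C[C@]12CCC(=O)C[C@H]1O2 | intermediate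
11 | [(4S)-4-bromo-5,5-dimethylcyclopent-1-en-1-yl]magnesium chloride | CC1(C)[C@@H](Br)CC=C1[Mg]Cl | intermediate
12 | chloromagnesium (1R,3R,6S)-3-[(4S)-4-bromo-5,5-dimethylcyclopent-1-en-1-yl]-6-methyl-7-oxabicyclo[4.1.0]heptan-3-olate | CC1(C)[C@@H](Br)CC=C1[C@@]1(O[Mg]Cl)CC[C@]2(C)O[C@@H]2C1 | intermediate
13 | (1R,3R,6S)-3-[(4S)-4-bromo-5,5-dimethylcyclopent-1-en-1-yl]-6-methyl-3-(triethylsilyloxy)-7-oxabicyclo[4.1.0]heptane | CC1(C)[C@@H](Br)CC=C1[C@@]1(O[Si](CC)(CC)CC)CC[C@]2(C)O[C@@H]2C1 | intermediate
14 | (1R,2R,5R)-2-bromo-5-[(4S)-4-bromo-5,5-dimethylcyclopent-1-en-1-yl]-2-methyl-5-(triethylsilyloxy)cyclohexan-1-ol | CC1(C)[C@@H](Br)CC=C1[C@@]1(O[Si](CC)(CC)CC)CC[C@@](C)(Br)[C@H](O)C1 | intermediate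
15 | {[(1R,3S,4S)-3-bromo-1-[(4S)-4-bromo-5,5-dimethylcyclopent-1-en-1-yl]-4-chloro-4-methylcyclohexyl]oxy}triethylsilane | CC1(C)[C@@H](Br)CC=C1[C@@]1(O[Si](CC)(CC)CC)CC[C@](C)(Cl)[C@@H](Br)C1 | intermediate
16 | (1R,3S,4S)-3-bromo-1-[(4S)-4-bromo-5,5-dimethylcyclopent-1-en-1-yl]-4-chloro-4-methylcyclohexan-1-ol | CC1(C)[C@@H](Br)CC=C1[C@@]1(O)CC[C@](C)(Cl)[C@@H](Br)C1 | intermediate
17 | N'-{[(1R,3S)-3-bromo-1-[(1R,3S,4S)-3-bromo-4-chloro-1-hydroxy-4-methylcyclohexyl]-2,2-dimethylcyclopentyl]methyl}octane-1-sulfonohydrazide | CC1(C)[C@@H](Br)CC[C@@]1(CNNS(=O)(=O)CCCCCCCC)[C@@]1(O)CC[C@](C)(Cl)[C@@H](Br)C1 | intermediate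
18 | (1R,3S,4S)-3-bromo-1-[(1R,3S)-3-bromo-1,2,2-trimethylcyclopentyl]-4-chloro-4-methylcyclohexan-1-ol | CC1(C)[C@@H](Br)CC[C@@]1(C)[C@@]1(O)CC[C@](C)(Cl)[C@@H](Br)C1 | target

Total step count: 9
Longest linear sequence: 8 steps (1, 2, 3, 4, 6, 7, 8, 9)

Steps most likely to fail

Step 9. The tertiary C1 radical sits between two fully substituted carbons. Its capture by the hydrazone may be slower than hydrogen abstraction, which would give net hydrogenation of the olefin, and the facial selectivity may be modest.
Fallback (tethered delivery of the carbon instead of intermolecular capture): the path sets out from 16. Silylation with chloro(iodomethyl)dimethylsilane and imidazole should give the (iodomethyl)dimethylsilyl ether F1. Selective iodine abstraction ((Me3Si)3SiH, Et3B/air, −20 °C) and 5-exo radical cyclisation onto C1 should give the spiro oxasilolane F2. Protodesilylation with buffered Bu4NF cleaves Si–C and Si–O and comes back to the route at 18.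

Step 7. The bromonium ion may be captured at the secondary carbon, may lose a proton to give an allylic bromide, or the acid may strip the silyl ether before the epoxide has reacted.
Fallback (bromine placed directly at its final carbon): the path sets out from 13. Dilithium tetrabromonickelate in THF opens the epoxide by SN2 at the secondary C5' and should give the secondary-bromide tertiary-alcohol bromohydrin F3. The same chloroenamine then activates the tertiary hydroxyl, the neighbouring bromine expels it, and chloride returns on the same face (retention through the bromonium ion). The path comes back to the route at 15.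

Step 6. The addition may show poor facial selectivity, or the ketone may be enolised with β-opening of the epoxide.
Fallback (C1' made non-stereogenic at the coupling, ring chirality set afterwards by a catalyst): the path sets out from 6 through 11.
- Addition to commercial 4-methylidenecyclohexan-1-one should give the exocyclic-olefin carbinol F4.
- A cobalt-hydride catalyst with a chiral ligand desymmetrises F4 by olefin isomerisation to the endocyclic olefin F5.
- Hydroxyl-directed epoxidation (VO(acac)2, t-BuOOH) of the unhindered ring olefin should give the cis-epoxy alcohol F6.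
- Silylation (Et3SiOTf, 2,6-lutidine) comes back to the route at 13.

Further compounds
F1 | step 9 | {[(1R,3S,4S)-3-bromo-1-[(4S)-4-bromo-5,5-dimethylcyclopent-1-en-1-yl]-4-chloro-4-methylcyclohexyl]oxy}(iodomethyl)dimethylsilane | CC1(C)[C@@H](Br)CC=C1[C@@]1(O[Si](C)(C)CI)CC[C@](C)(Cl)[C@@H](Br)C1
F2 | step 9 | dispiro oxasilolane with the ring C1'–O–SiMe2–CH2–C1 (CH2 trans to C3–Br) | CC1(C)[C@@H](Br)CC[C@]12C[Si](C)(C)O[C@@]23CC[C@](C)(Cl)[C@@H](Br)C3
F3 | step 7 | (1S,2S,4R)-2-bromo-4-[(4S)-4-bromo-5,5-dimethylcyclopent-1-en-1-yl]-1-methyl-4-(triethylsilyloxy)cyclohexan-1-ol | CC1(C)[C@@H](Br)CC=C1[C@@]1(O[Si](CC)(CC)CC)CC[C@](C)(O)[C@@H](Br)C1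
F4 | step 6 | 1-[(4S)-4-bromo-5,5-dimethylcyclopent-1-en-1-yl]-4-methylidenecyclohexan-1-ol | CC1(C)[C@@H](Br)CC=C1C1(O)CCC(=C)CC1
F5 | step 6 | (1R)-1-[(4S)-4-bromo-5,5-dimethylcyclopent-1-en-1-yl]-4-methylcyclohex-3-en-1-ol | CC1(C)[C@@H](Br)CC=C1[C@@]1(O)CCC(C)=CC1
F6 | step 6 | (1R,3R,6S)-3-[(4S)-4-bromo-5,5-dimethylcyclopent-1-en-1-yl]-6-methyl-7-oxabicyclo[4.1.0]heptan-3-ol | CC1(C)[C@@H](Br)CC=C1[C@@]1(O)CC[C@]2(C)O[C@@H]2C1
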